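**Retrosynthetic overview**
- The styryl C=C is made last by cross-metathesis. The side-chain carbinol C–C bond comes from a syn-aldol of a cis-fused γ-lactone, a temporary ring that ties the axial 4-OH to the two-carbon arm on C-3 and is opened again at the olefination stage.
- The lactone comes from a 3-vinyl-oxan-4-ol. Its oxane ring is made in one operation from an (S,Z)-δ-hydroxy allylboronate and an (E)-enal by a domino oxa-Michael/intramolecular allylboration (a [3+3] union that forms O-1–C-6 and C-3–C-4).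
- Enabling feature: in the oxane, ether carbon C-6 and carbinol C-4 are 1,3-related across the C-5 methylene, which is the pattern of a β-alkoxy aldehyde (enal + alcohol). C-3 lies between the benzylic ether carbon C-2 and C-4 and carries a carbon branch cis to the axial 4-OH, which is the γ-carbon of a (Z)-allylboronate.
- Ring order: oxane first (key step), then the temporary γ-lactone fused at C-3/C-4.
- Building blocks: 4-hydroxybenzaldehyde and methyl 3-(4-hydroxyphenyl)propanoate; all phenols are carried as TIPS ethers.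

Key step: step 12

Remark: oxane numbering is used for the ring (O-1, C-2 aryl, C-3, C-4 hydroxyl, C-5, C-6). TIPS = triisopropylsilyl, TES = triethylsilyl, Bpin = 4,4,5,5-tetramethyl-1,3,2-dioxaborolan-2-yl. The aryl TIPS ethers are assumed to survive every step up to the final fluoride treatment.

**Route**

Step 1
Reactants: 1 4-hydroxybenzaldehyde; 2 chlorotriisopropylsilane
Product: 3 4-(TIPSO)benzaldehyde
Conditions: TIPSCl, imidazole, DMF, rt
Reagents that add atoms: chlorotriisopropylsilane (2), CC(C)[Si](Cl)(C(C)C)C(C)C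
Why: Silylation of the phenol gives a base- and hydride-stable, fluoride-labile aryl ether.

Step 2
Reactants: 3 4-(TIPSO)benzaldehyde; 4 vinylmagnesium bromide
Product: 5 rac-1-[4-(TIPSO)phenyl]prop-2-en-1-ol
Conditions: THF, −78 → 0 °C; then H2O
Reagents that add atoms: vinylmagnesium bromide (4), C=C[Mg]Br
Why: Grignard 1,2-addition to the aldehyde gives the racemic allylic alcohol.

Step 3
Reactants: 5 rac-1-[4-(TIPSO)phenyl]prop-2-en-1-ol
Product: 6 (1S)-1-[4-(TIPSO)phenyl]prop-2-en-1-ol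
Conditions: Novozym 435 (CAL-B), vinyl acetate, MTBE, 30 °C, stopped near half conversion; chromatography
Reagents that add atoms: none
Why: Lipase-catalysed kinetic resolution: CAL-B acylates the (R)-enantiomer of 1-aryl carbinols (Kazlauskas rule), so the (S)-alcohol is recovered and later becomes C-2 of the oxane.

Step 4
Reactants: 7 allylmagnesium bromide; 8 triisopropyl borate
Product: 9 diisopropyl allylboronate
Conditions: Et2O, −78 °C → rt; HCl (Et2O), 0 °C; distillation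
Reagents that add atoms: allylmagnesium bromide (7), C=CC[Mg]Br
Why: Borylation of a Grignard reagent followed by acid cleavage of the borate salt gives the exchangeable allylboronic ester.

Step 5
Reactants: 6 (1S)-1-[4-(TIPSO)phenyl]prop-2-en-1-ol; 9 diisopropyl allylboronate; 10 pinacol
Product: 13 (1S,2Z)-1-[4-(TIPSO)phenyl]-4-(Bpin)but-2-en-1-ol, via mixed allylboronate ester 11 (not isolated), via cyclic allylboronate 12 (not isolated)
Conditions: 9, CH2Cl2, rt, evacuation; Grubbs II (5 mol %), CH2Cl2, 40 °C; pinacol, rt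
Reagents that add atoms: diisopropyl allylboronate (9), C=CCB(OC(C)C)OC(C)C; pinacol (10), CC(C)(O)C(C)(C)O
Why: Boronic ester annulation: transesterification tethers the allylboron unit to the alcohol, ring-closing metathesis in a six-membered ring can only give the Z-alkene, and pinacol then displaces both B–O bonds to release the (Z)-allyl pinacol boronate with the free alcohol and the carbinol centre untouched.

Step 6
Reactants: 14 methyl 3-(4-hydroxyphenyl)propanoate; 2 chlorotriisopropylsilane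
Product: 15 methyl 3-[4-(TIPSO)phenyl]propanoate
Conditions: TIPSCl, imidazole, DMF, rt
Reagents that add atoms: chlorotriisopropylsilane (2), CC(C)[Si](Cl)(C(C)C)C(C)C
Why: Silylation of the phenol, as in step 1.

Step 7
Reactants: 15 methyl 3-[4-(TIPSO)phenyl]propanoate
Product: 16 3-[4-(TIPSO)phenyl]propanal
Conditions: DIBAL-H, CH2Cl2, −78 °C; Rochelle salt
Reagents that add atoms: none
Why: Partial reduction of the ester stops at the aldehyde because the tetrahedral aluminate is stable at −78 °C.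

Step 8
Reactants: 16 3-[4-(TIPSO)phenyl]propanal; 17 (triphenylphosphoranylidene)acetaldehyde
Product: 18 (2E)-5-[4-(TIPSO)phenyl]pent-2-enal
Conditions: toluene, 80 °C
Reagents that add atoms: (triphenylphosphoranylidene)acetaldehyde (17), O=CC=P(c1ccccc1)(c1ccccc1)c1ccccc1
Why: Wittig reaction with a stabilised ylide gives the (E)-enal.

Step 9
Reactants: 16 3-[4-(TIPSO)phenyl]propanal; 19 (methoxymethyl)triphenylphosphonium chloride
Product: 20 1-methoxy-4-[4-(TIPSO)phenyl]but-1-ene (E/Z mixture)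
Conditions: KOtBu, THF, 0 °C → rt
Reagents that add atoms: (methoxymethyl)triphenylphosphonium chloride (19), COC[P+](c1ccccc1)(c1ccccc1)c1ccccc1.[Cl-]
Why: Wittig methoxymethylenation is the standard one-carbon homologation of an aldehyde; the enol ether geometry is irrelevant.

Step 10
Reactants: 20 1-methoxy-4-[4-(TIPSO)phenyl]but-1-ene; 21 water
Product: 22 4-[4-(TIPSO)phenyl]butanal
Conditions: 2 M HCl, THF, rt
Reagents that add atoms: water (21), O
Why: Acid hydrolysis of the enol ether releases the homologated aldehyde, and the aryl TIPS ether tolerates dilute acid.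

Step 11
Reactants: 3 4-(TIPSO)benzaldehyde; 23 methyltriphenylphosphonium bromide
Product: 24 1-ethenyl-4-(TIPSO)benzene
Conditions: KOtBu, THF, 0 °C → rt
Reagents that add atoms: methyltriphenylphosphonium bromide (23), C[P+](c1ccccc1)(c1ccccc1)c1ccccc1.[Br-]
Why: Wittig methylenation gives the styrene partner for the final cross-metathesis.

Step 12
Reactants: 13 (1S,2Z)-1-[4-(TIPSO)phenyl]-4-(Bpin)but-2-en-1-ol; 18 (2E)-5-[4-(TIPSO)phenyl]pent-2-enal
Product: 27 (2S,3S,4S,6S)-3-ethenyl-2-[4-(TIPSO)phenyl]-6-{2-[4-(TIPSO)phenyl]ethyl}oxan-4-ol, via β-alkoxy aldehyde 25 (not isolated), via O-boryl ether 26 (not isolated)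
Conditions: (R)-α,α-diphenylprolinol TMS ether (20 mol %), PhCO2H (20 mol %), H2O (2 equiv), toluene, 0 °C → rt; aq. NaHCO3 work-up
Reagents that add atoms: (2E)-5-[4-(TIPSO)phenyl]pent-2-enal (18), O=C/C=C/CCc1ccc(O[Si](C(C)C)(C(C)C)C(C)C)cc1
Why: Proposed new method: the amine turns enal 18 into its iminium ion, the alcohol of 13 adds reversibly to the β-carbon (oxa-Michael, O-1–C-6 bond), hydrolysis releases β-alkoxy aldehyde 25, and its aldehyde is allylated by the tethered (Z)-allylboronate through a closed six-membered boron transition state (C-3–C-4 bond), giving borate 26 and, after hydrolysis, 27. The closest known reaction types are the iminium-catalysed conjugate addition of O-nucleophiles to enals and the domino hydroformylation–allylboration, in which an aldehyde generated next to an inert allylboronate is trapped intramolecularly. The oxane closes in the C–C bond-forming event as a 6-exo-trig attack on the aldehyde, through a chair fused cis to the boron-containing chair. C-2 is carried in from 13; C-3 is set by allylic 1,3-strain (C-2–H eclipses the Z-alkene, attack occurs on the face of the tethering oxygen, aryl equatorial, hence 2,3-trans); C-4 is set by the Z geometry of the boronate (Z gives 3,4-cis, the axial hydroxyl); C-6 is set dynamically, because the C-6 epimers of 25 interconvert by retro-oxa-Michael and only the epimer with the arylethyl chain equatorial avoids a 1,3-diaxial clash with the axial carbonyl oxygen, a preference the (R)-catalyst should reinforce. The step needs conjugate O-addition followed by cyclisation to outrun direct 1,2-allylboration of 18; this rests on the low intermolecular reactivity of γ-substituted (Z)-allyl pinacol boronates towards enals, the high effective molarity of the six-membered closure, and the fact that the amine activates only the enal.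

Step 13
Reactants: 27 (2S,3S,4S,6S)-3-ethenyl-2-[4-(TIPSO)phenyl]-6-{2-[4-(TIPSO)phenyl]ethyl}oxan-4-ol; 28 hydrogen peroxide
Product: 29 (2S,3S,4S,6S)-3-(2-hydroxyethyl)-2-[4-(TIPSO)phenyl]-6-{2-[4-(TIPSO)phenyl]ethyl}oxan-4-ol
Conditions: 9-BBN (excess), THF, 0 °C → rt; then H2O2, aq. NaOH, 0 °C
Reagents that add atoms: hydrogen peroxide (28), OO
Why: Anti-Markovnikov hydroboration–oxidation of the only alkene gives the primary alcohol without touching a stereocentre.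

Step 14
Reactants: 29 (2S,3S,4S,6S)-3-(2-hydroxyethyl)-2-[4-(TIPSO)phenyl]-6-{2-[4-(TIPSO)phenyl]ethyl}oxan-4-ol
Product: 30 (3aS,4S,6S,7aS)-4-[4-(TIPSO)phenyl]-6-{2-[4-(TIPSO)phenyl]ethyl}hexahydro-4H-furo[3,2-c]pyran-2(3H)-one (cis-fused γ-lactone)
Conditions: TEMPO (20 mol %), PhI(OAc)2, CH2Cl2, rt
Reagents that add atoms: none
Why: TEMPO/PhI(OAc)2 oxidative lactonisation: the primary alcohol is oxidised selectively, the aldehyde is captured as a lactol by the cis (axial) 4-OH, and the lactol is oxidised to the cis-fused γ-lactone.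

Step 15
Reactants: 30 cis-fused γ-lactone; 22 4-[4-(TIPSO)phenyl]butanal
Product: 31 (3R,3aS,4S,6S,7aS)-3-{(1S)-1-hydroxy-4-[4-(TIPSO)phenyl]butyl}-4-[4-(TIPSO)phenyl]-6-{2-[4-(TIPSO)phenyl]ethyl}hexahydro-4H-furo[3,2-c]pyran-2(3H)-one
Conditions: LDA, THF, −78 °C; Cp2ZrCl2, −78 → −20 °C; 22, −78 °C; then H2O
Reagents that add atoms: 4-[4-(TIPSO)phenyl]butanal (22), O=CCCCc1ccc(O[Si](C(C)C)(C(C)C)C(C)C)cc1
Why: Zirconium enolate aldol addition: the enolate of the cis-fused lactone reacts on its convex face, anti to the oxane ring, which sets the lactone α-centre, and zirconium enolates give the syn (erythro) aldol irrespective of enolate geometry, which sets the (S)-carbinol.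

Step 16
Reactants: 31 aldol adduct; 32 triethylsilyl trifluoromethanesulfonate
Product: 33 (3R,3aS,4S,6S,7aS)-3-{(1S)-1-(triethylsilyloxy)-4-[4-(TIPSO)phenyl]butyl}-4-[4-(TIPSO)phenyl]-6-{2-[4-(TIPSO)phenyl]ethyl}hexahydro-4H-furo[3,2-c]pyran-2(3H)-one
Conditions: TESOTf, 2,6-lutidine, CH2Cl2, −78 → 0 °C
Reagents that add atoms: triethylsilyl trifluoromethanesulfonate (32), CC[Si](CC)(CC)OS(=O)(=O)C(F)(F)F
Why: Silylation of the β-hydroxyl blocks retro-aldol cleavage during the basic olefination.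

Step 17
Reactants: 33 TES-protected aldol lactone
Product: 34 (3R,3aS,4S,6S,7aS)-3-{(1S)-1-(triethylsilyloxy)-4-[4-(TIPSO)phenyl]butyl}-4-[4-(TIPSO)phenyl]-6-{2-[4-(TIPSO)phenyl]ethyl}hexahydro-4H-furo[3,2-c]pyran-2-ol (anomeric mixture)
Conditions: DIBAL-H, CH2Cl2, −78 °C; Rochelle salt
Reagents that add atoms: none
Why: Partial reduction of a γ-lactone with DIBAL-H at low temperature stops at the lactol.

Step 18
Reactants: 34 lactol; 23 methyltriphenylphosphonium bromide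
Product: 35 (2S,3S,4S,6S)-3-{(3R,4S)-4-(triethylsilyloxy)-7-[4-(TIPSO)phenyl]hept-1-en-3-yl}-2-[4-(TIPSO)phenyl]-6-{2-[4-(TIPSO)phenyl]ethyl}oxan-4-ol
Conditions: KHMDS, THF, 0 °C; then 34, −20 °C → rt
Reagents that add atoms: methyltriphenylphosphonium bromide (23), C[P+](c1ccccc1)(c1ccccc1)c1ccccc1.[Br-]
Why: Wittig methylenation of the lactol through its open hydroxy-aldehyde form opens the temporary lactone ring, frees the axial 4-OH, and is fast enough with the unstabilised ylide to leave the α-stereocentre intact.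

Step 19
Reactants: 35 terminal alkene; 24 1-ethenyl-4-(TIPSO)benzene
Product: 36 (2S,3S,4S,6S)-3-{(1E,3R,4S)-4-(triethylsilyloxy)-1,7-bis[4-(TIPSO)phenyl]hept-1-en-3-yl}-2-[4-(TIPSO)phenyl]-6-{2-[4-(TIPSO)phenyl]ethyl}oxan-4-ol
Conditions: Hoveyda–Grubbs II (10 mol %), 24 (excess), CH2Cl2, 40 °C
Reagents that add atoms: 1-ethenyl-4-(TIPSO)benzene (24), C=Cc1ccc(O[Si](C(C)C)(C(C)C)C(C)C)cc1
Why: Olefin cross-metathesis with a styrene gives the conjugated (E)-alkene under neutral conditions that cannot epimerise the allylic centre.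

Step 20
Reactants: 36 fully protected target
Product: 37 4-[(2S,3S,4S,6S)-4-hydroxy-3-[(1E,3R,4S)-4-hydroxy-1,7-bis(4-hydroxyphenyl)hept-1-en-3-yl]-6-[2-(4-hydroxyphenyl)ethyl]oxan-2-yl]phenol
Conditions: TBAF, AcOH, THF, 0 °C → rt
Reagents that add atoms: none
Why: Fluoride-mediated desilylation removes the four aryl TIPS ethers and the TES ether in one operation; the acetic acid buffer keeps the phenols protonated so the benzylic ring ether at C-2 is not opened.

**Compound list**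

1 | 4-hydroxybenzaldehyde | O=Cc1ccc(O)cc1 | starting material
2 | chlorotriisopropylsilane | CC(C)[Si](Cl)(C(C)C)C(C)C | starting material
3 | 4-(triisopropylsilyloxy)benzaldehyde | O=Cc1ccc(O[Si](C(C)C)(C(C)C)C(C)C)cc1 | intermediate
4 | vinylmagnesium bromide | C=C[Mg]Br | starting material
5 | rac-1-[4-(TIPSO)phenyl]prop-2-en-1-ol | C=CC(O)c1ccc(O[Si](C(C)C)(C(C)C)C(C)C)cc1 | intermediate
6 | (1S)-1-[4-(TIPSO)phenyl]prop-2-en-1-ol | O[C@H](c1ccc(O[Si](C(C)C)(C(C)C)C(C)C)cc1)C=C | intermediate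
7 | allylmagnesium bromide | C=CC[Mg]Br | starting material
8 | triisopropyl borate | CC(C)OB(OC(C)C)OC(C)C | starting material
9 | diisopropyl allylboronate | C=CCB(OC(C)C)OC(C)C | intermediate
10 | pinacol | CC(C)(O)C(C)(C)O | starting material
11 | isopropyl (1S)-1-[4-(TIPSO)phenyl]prop-2-en-1-yl allylboronate (mixed ester) | C=CCB(OC(C)C)O[C@H](c1ccc(O[Si](C(C)C)(C(C)C)C(C)C)cc1)C=C | intermediate
12 | (6S)-2-isopropoxy-6-[4-(TIPSO)phenyl]-3,6-dihydro-2H-1,2-oxaborinine | CC(C)OB1CC=C[C@@H](c2ccc(O[Si](C(C)C)(C(C)C)C(C)C)cc2)O1 | intermediate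
13 | (1S,2Z)-1-[4-(TIPSO)phenyl]-4-(Bpin)but-2-en-1-ol | O[C@H](c1ccc(O[Si](C(C)C)(C(C)C)C(C)C)cc1)/C=C\CB1OC(C)(C)C(C)(C)O1 | intermediate
14 | methyl 3-(4-hydroxyphenyl)propanoate | COC(=O)CCc1ccc(O)cc1 | starting material
15 | methyl 3-[4-(TIPSO)phenyl]propanoate | COC(=O)CCc1ccc(O[Si](C(C)C)(C(C)C)C(C)C)cc1 | intermediate
16 | 3-[4-(TIPSO)phenyl]propanal | O=CCCc1ccc(O[Si](C(C)C)(C(C)C)C(C)C)cc1 | intermediate
17 | (triphenylphosphoranylidene)acetaldehyde | O=CC=P(c1ccccc1)(c1ccccc1)c1ccccc1 | starting material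
18 | (2E)-5-[4-(TIPSO)phenyl]pent-2-enal | O=C/C=C/CCc1ccc(O[Si](C(C)C)(C(C)C)C(C)C)cc1 | intermediate
19 | (methoxymethyl)triphenylphosphonium chloride | COC[P+](c1ccccc1)(c1ccccc1)c1ccccc1.[Cl-] | starting material
20 | 1-methoxy-4-[4-(TIPSO)phenyl]but-1-ene (E/Z mixture) | COC=CCCc1ccc(O[Si](C(C)C)(C(C)C)C(C)C)cc1 | intermediate
21 | water | O | starting material
22 | 4-[4-(TIPSO)phenyl]butanal | O=CCCCc1ccc(O[Si](C(C)C)(C(C)C)C(C)C)cc1 | intermediate
23 | methyltriphenylphosphonium bromide | C[P+](c1ccccc1)(c1ccccc1)c1ccccc1.[Br-] | starting material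
24 | 1-ethenyl-4-(triisopropylsilyloxy)benzene | C=Cc1ccc(O[Si](C(C)C)(C(C)C)C(C)C)cc1 | intermediate
25 | (3S)-3-{[(1S,2Z)-1-[4-(TIPSO)phenyl]-4-(Bpin)but-2-en-1-yl]oxy}-5-[4-(TIPSO)phenyl]pentanal | O=CC[C@H](CCc1ccc(O[Si](C(C)C)(C(C)C)C(C)C)cc1)O[C@H](c1ccc(O[Si](C(C)C)(C(C)C)C(C)C)cc1)/C=C\CB1OC(C)(C)C(C)(C)O1 | intermediate
26 | 2-{[(2S,3S,4S,6S)-3-ethenyl-2-[4-(TIPSO)phenyl]-6-{2-[4-(TIPSO)phenyl]ethyl}oxan-4-yl]oxy}-4,4,5,5-tetramethyl-1,3,2-dioxaborolane | C=C[C@@H]1[C@@H](c2ccc(O[Si](C(C)C)(C(C)C)C(C)C)cc2)O[C@@H](CCc2ccc(O[Si](C(C)C)(C(C)C)C(C)C)cc2)C[C@@H]1OB1OC(C)(C)C(C)(C)O1 | intermediate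
27 | (2S,3S,4S,6S)-3-ethenyl-2-[4-(TIPSO)phenyl]-6-{2-[4-(TIPSO)phenyl]ethyl}oxan-4-ol (aryl, vinyl and chain equatorial, OH axial) | C=C[C@@H]1[C@@H](c2ccc(O[Si](C(C)C)(C(C)C)C(C)C)cc2)O[C@@H](CCc2ccc(O[Si](C(C)C)(C(C)C)C(C)C)cc2)C[C@@H]1O | intermediate
28 | hydrogen peroxide | OO | starting material
29 | (2S,3S,4S,6S)-3-(2-hydroxyethyl)-2-[4-(TIPSO)phenyl]-6-{2-[4-(TIPSO)phenyl]ethyl}oxan-4-ol | OCC[C@@H]1[C@@H](c2ccc(O[Si](C(C)C)(C(C)C)C(C)C)cc2)O[C@@H](CCc2ccc(O[Si](C(C)C)(C(C)C)C(C)C)cc2)C[C@@H]1O | intermediate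
30 | (3aS,4S,6S,7aS)-4-[4-(TIPSO)phenyl]-6-{2-[4-(TIPSO)phenyl]ethyl}hexahydro-4H-furo[3,2-c]pyran-2(3H)-one | O=C1C[C@@H]2[C@@H](c3ccc(O[Si](C(C)C)(C(C)C)C(C)C)cc3)O[C@@H](CCc3ccc(O[Si](C(C)C)(C(C)C)C(C)C)cc3)C[C@@H]2O1 | intermediate
31 | (3R,3aS,4S,6S,7aS)-3-{(1S)-1-hydroxy-4-[4-(TIPSO)phenyl]butyl}-4-[4-(TIPSO)phenyl]-6-{2-[4-(TIPSO)phenyl]ethyl}hexahydro-4H-furo[3,2-c]pyran-2(3H)-one | O=C1[C@@H]([C@@H](O)CCCc2ccc(O[Si](C(C)C)(C(C)C)C(C)C)cc2)[C@@H]2[C@@H](c3ccc(O[Si](C(C)C)(C(C)C)C(C)C)cc3)O[C@@H](CCc3ccc(O[Si](C(C)C)(C(C)C)C(C)C)cc3)C[C@@H]2O1 | intermediate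
32 | triethylsilyl trifluoromethanesulfonate | CC[Si](CC)(CC)OS(=O)(=O)C(F)(F)F | starting material
33 | (3R,3aS,4S,6S,7aS)-3-{(1S)-1-(triethylsilyloxy)-4-[4-(TIPSO)phenyl]butyl}-4-[4-(TIPSO)phenyl]-6-{2-[4-(TIPSO)phenyl]ethyl}hexahydro-4H-furo[3,2-c]pyran-2(3H)-one | O=C1[C@@H]([C@@H](O[Si](CC)(CC)CC)CCCc2ccc(O[Si](C(C)C)(C(C)C)C(C)C)cc2)[C@@H]2[C@@H](c3ccc(O[Si](C(C)C)(C(C)C)C(C)C)cc3)O[C@@H](CCc3ccc(O[Si](C(C)C)(C(C)C)C(C)C)cc3)C[C@@H]2O1 | intermediate
34 | (3R,3aS,4S,6S,7aS)-3-{(1S)-1-(triethylsilyloxy)-4-[4-(TIPSO)phenyl]butyl}-4-[4-(TIPSO)phenyl]-6-{2-[4-(TIPSO)phenyl]ethyl}hexahydro-4H-furo[3,2-c]pyran-2-ol (anomeric mixture) | OC1[C@@H]([C@@H](O[Si](CC)(CC)CC)CCCc2ccc(O[Si](C(C)C)(C(C)C)C(C)C)cc2)[C@@H]2[C@@H](c3ccc(O[Si](C(C)C)(C(C)C)C(C)C)cc3)O[C@@H](CCc3ccc(O[Si](C(C)C)(C(C)C)C(C)C)cc3)C[C@@H]2O1 | intermediate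
35 | (2S,3S,4S,6S)-3-{(3R,4S)-4-(triethylsilyloxy)-7-[4-(TIPSO)phenyl]hept-1-en-3-yl}-2-[4-(TIPSO)phenyl]-6-{2-[4-(TIPSO)phenyl]ethyl}oxan-4-ol | C=C[C@H]([C@@H]1[C@@H](c2ccc(O[Si](C(C)C)(C(C)C)C(C)C)cc2)O[C@@H](CCc2ccc(O[Si](C(C)C)(C(C)C)C(C)C)cc2)C[C@@H]1O)[C@@H](O[Si](CC)(CC)CC)CCCc1ccc(O[Si](C(C)C)(C(C)C)C(C)C)cc1 | intermediate
36 | (2S,3S,4S,6S)-3-{(1E,3R,4S)-4-(triethylsilyloxy)-1,7-bis[4-(TIPSO)phenyl]hept-1-en-3-yl}-2-[4-(TIPSO)phenyl]-6-{2-[4-(TIPSO)phenyl]ethyl}oxan-4-ol | CC(C)[Si](Oc1ccc(/C=C/[C@H]([C@@H]2[C@@H](c3ccc(O[Si](C(C)C)(C(C)C)C(C)C)cc3)O[C@@H](CCc3ccc(O[Si](C(C)C)(C(C)C)C(C)C)cc3)C[C@@H]2O)[C@@H](O[Si](CC)(CC)CC)CCCc2ccc(O[Si](C(C)C)(C(C)C)C(C)C)cc2)cc1)(C(C)C)C(C)C | intermediate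
37 | 4-[(2S,3S,4S,6S)-4-hydroxy-3-[(1E,3R,4S)-4-hydroxy-1,7-bis(4-hydroxyphenyl)hept-1-en-3-yl]-6-[2-(4-hydroxyphenyl)ethyl]oxan-2-yl]phenol | Oc1ccc(/C=C/[C@H]([C@@H]2[C@@H](c3ccc(O)cc3)O[C@@H](CCc3ccc(O)cc3)C[C@@H]2O)[C@@H](O)CCCc2ccc(O)cc2)cc1 | target

**Totals**

Total step count: 20. Longest linear sequence: 13 steps (1, 2, 3, 5, 12–20).

**Steps most likely to fail**

1. Step 12 (Proposed new method). Conjugate addition of the hindered secondary alcohol to the enal may be too slow or too unfavourable, so that direct 1,2-allylboration of the enal, or allylation of an iminium ion, takes over. The fallback builds the same oxane by a Prins cyclisation and rejoins the route at lactone 30. It sets out from aldehyde 16 and aldehyde 3. Brown allylation of 16 with (+)-Ipc2B(allyl) gives (3S)-1-[4-(TIPSO)phenyl]hex-5-en-3-ol F1. Cross-metathesis of F1 with methyl but-3-enoate (Grubbs II) gives methyl (3E,6S)-6-hydroxy-8-[4-(TIPSO)phenyl]oct-3-enoate F2. Prins cyclisation of F2 with 3 (TFA, CH2Cl2) should give the all-equatorial 4-trifluoroacetoxy oxane F3, which K2CO3/MeOH converts into the equatorial alcohol F4. Dess–Martin oxidation gives the oxan-4-one F5. L-Selectride delivers hydride from the equatorial side, and the resulting axial alkoxide closes onto the ester to give 30.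

2. Step 15. Simple diastereoselection at the carbinol may be poor, because the fixed E-geometry of the lactone enolate favours the anti adduct through a chair transition state if transmetalation to zirconium is incomplete. The fallback sets out from 30 and rejoins at 31. A plain lithium enolate aldol of 30 with 22 gives 31 together with its (1R)-carbinol epimer F6. Dess–Martin oxidation converges the mixture on the 3-acyl lactone F7, whose α-centre settles on the convex face. Chelation-controlled reduction of F7 with Zn(BH4)2 (hydride anti to the α-substituent of the zinc chelate) should give the syn alcohol 31.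

3. Step 19. Cross-metathesis may stall at the hindered, allylically branched alkene while the styrene partner homodimerises. The fallback sets out from lactol 34 and aldehyde 3 and rejoins at 36. NaBH4 reduction of 3 gives [4-(TIPSO)phenyl]methanol F8, PBr3 gives 1-(bromomethyl)-4-(TIPSO)benzene F9, and PBu3 gives tributyl[4-(TIPSO)benzyl]phosphonium bromide F10. The ylide from F10 (KHMDS, THF) reacts with 34 in an E-selective Wittig reaction of a trialkylphosphonium semi-stabilised ylide and gives 36 directly.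

**Further compounds**

F1 | step 12 | (3S)-1-[4-(TIPSO)phenyl]hex-5-en-3-ol | C=CC[C@@H](O)CCc1ccc(O[Si](C(C)C)(C(C)C)C(C)C)cc1
F2 | step 12 | methyl (3E,6S)-6-hydroxy-8-[4-(TIPSO)phenyl]oct-3-enoate | COC(=O)C/C=C/C[C@@H](O)CCc1ccc(O[Si](C(C)C)(C(C)C)C(C)C)cc1
F3 | step 12 | methyl 2-[(2S,3S,4R,6S)-2-[4-(TIPSO)phenyl]-6-{2-[4-(TIPSO)phenyl]ethyl}-4-(trifluoroacetoxy)oxan-3-yl]acetate | COC(=O)C[C@@H]1[C@@H](c2ccc(O[Si](C(C)C)(C(C)C)C(C)C)cc2)O[C@@H](CCc2ccc(O[Si](C(C)C)(C(C)C)C(C)C)cc2)C[C@H]1OC(=O)C(F)(F)F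
F4 | step 12 | methyl 2-[(2S,3S,4R,6S)-4-hydroxy-2-[4-(TIPSO)phenyl]-6-{2-[4-(TIPSO)phenyl]ethyl}oxan-3-yl]acetate | COC(=O)C[C@@H]1[C@@H](c2ccc(O[Si](C(C)C)(C(C)C)C(C)C)cc2)O[C@@H](CCc2ccc(O[Si](C(C)C)(C(C)C)C(C)C)cc2)C[C@H]1O
F5 | step 12 | methyl 2-[(2S,3R,6S)-4-oxo-2-[4-(TIPSO)phenyl]-6-{2-[4-(TIPSO)phenyl]ethyl}oxan-3-yl]acetate | COC(=O)C[C@@H]1[C@@H](c2ccc(O[Si](C(C)C)(C(C)C)C(C)C)cc2)O[C@@H](CCc2ccc(O[Si](C(C)C)(C(C)C)C(C)C)cc2)CC1=O
F6 | step 15 | (3R,3aS,4S,6S,7aS)-3-{(1R)-1-hydroxy-4-[4-(TIPSO)phenyl]butyl}-4-[4-(TIPSO)phenyl]-6-{2-[4-(TIPSO)phenyl]ethyl}hexahydro-4H-furo[3,2-c]pyran-2(3H)-one | O=C1[C@@H]([C@H](O)CCCc2ccc(O[Si](C(C)C)(C(C)C)C(C)C)cc2)[C@@H]2[C@@H](c3ccc(O[Si](C(C)C)(C(C)C)C(C)C)cc3)O[C@@H](CCc3ccc(O[Si](C(C)C)(C(C)C)C(C)C)cc3)C[C@@H]2O1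
F7 | step 15 | (3R,3aS,4S,6S,7aS)-3-{4-[4-(TIPSO)phenyl]butanoyl}-4-[4-(TIPSO)phenyl]-6-{2-[4-(TIPSO)phenyl]ethyl}hexahydro-4H-furo[3,2-c]pyran-2(3H)-one | O=C1[C@@H](C(=O)CCCc2ccc(O[Si](C(C)C)(C(C)C)C(C)C)cc2)[C@@H]2[C@@H](c3ccc(O[Si](C(C)C)(C(C)C)C(C)C)cc3)O[C@@H](CCc3ccc(O[Si](C(C)C)(C(C)C)C(C)C)cc3)C[C@@H]2O1
F8 | step 19 | [4-(triisopropylsilyloxy)phenyl]methanol | OCc1ccc(O[Si](C(C)C)(C(C)C)C(C)C)cc1
F9 | step 19 | 1-(bromomethyl)-4-(triisopropylsilyloxy)benzene | BrCc1ccc(O[Si](C(C)C)(C(C)C)C(C)C)cc1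
F10 | step 19 | tributyl[4-(triisopropylsilyloxy)benzyl]phosphonium bromide | CCCC[P+](CCCC)(CCCC)Cc1ccc(O[Si](C(C)C)(C(C)C)C(C)C)cc1.[Br-]
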